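Count half-lives, one count for each substrate, on the clock of the spring run, which is this very flask followed so far.

| setting | spring | noon | flask |
|---|---|---|---|
| left-handed substrate | 20 mM | 20 mM | 20 mM |
| right-handed substrate | 20 mM | 20 mM | 20 mM |
| reagent | 4 equiv | 4 equiv | 4.00 equiv |
| free catalyst | 12 mol% | 12 mol% | 12 mol% |
| precatalyst | 1 mol% | 0.67 mol% | 1 mol% |
| remark | the very flask that is asked about, followed so far | run made earlier |  |
| time |  |  | 12 h |

- spring (time / h: left-handed product / %, right-handed product / %): 0.833: 12.8, 6.6; 2.00: 24.8, 12.8; 4.00: 36.6, 19.6; 6.00: 42.6, 26.3
- noon (time / h: left-handed product / %, right-handed product / %): 1.33: 19.8, 9.1; 2.50: 29.1, 14.4; 4.00: 36.7, 19.7; 5.00: 40.3, 23.2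

(scatter of a reading: 0.5 percentage points)

- left-handed product and right-handed product together, in percent of the left-handed substrate and right-handed substrate charged together, at 12 h
- excess of left-handed product over right-handed product in the product at 12 h
- whether the exchange between left-handed substrate and right-handed substrate keeps pace with the reaction: how far the product's excess at 12 h gets from its value without exchange to its value with instant exchange (above 80 % keeps pace, below 20 % hardly takes part, else lags behind)

- free catalyst is single-handed; left-handed substrate and right-handed substrate are mirror images of each other, charged as a racemate, each of them at the stated concentration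
- an excess is the difference of the two amounts in percent of their sum
- an excess is below zero if the other one leads

The spring run starts at a slope of 0.233 h⁻¹ in fractions of the charge, averaged up to the first reading. By 2.00 h, 50.4 % of the left-handed substrate's own charge stands, so that is my reading of its first half-life. Left-handed product overtakes right-handed substrate near 3.33 h, by straight interpolation. At 6.00 h the fractions left are 14.8 % and 47.4 %, left-handed then right-handed, so the ratio of the two counts is 2.56. This is the selectivity factor, the half-lives the left-handed substrate passes per half-life of the right-handed one.

I assume each conversion takes one reagent. The reagent charge is then twice what both substrates need, so the level ahead is full conversion. Between the last two readings the right-handed substrate has a half-life of 5.57 h, which allows 1.08 more half-lives by 12 h. That leaves 22.5 % of the right-handed substrate and, through the ratio, 2.19 % of the left-handed. My reckoning is a yield of 87.7 % and an excess of 11.6 %. Reagent sinks from 71.9 % to 65.5 % across those readings, so I hold that yield a little high.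

The forecast gives 86 % (80 % to 91 %), below mine, and an excess of 12 % (8 % to 18 %), like mine, with exchange that hardly takes part. Its grounds: “That is simple kinetic resolution, with no visible feeding of the fast substrate from the slow one.”

The flask gives 85.0 % and an excess of 15.5 %, and its exchange hardly takes part, getting 5.5 % of the way.

    reagent + free catalyst + left-handed substrate → free catalyst + left-handed product (k = 2080 L² mol⁻² h⁻¹)
    reagent + free catalyst + right-handed substrate → free catalyst + right-handed product (k = 818 L² mol⁻² h⁻¹)
    left-handed substrate + racemization catalyst ⇌ right-handed substrate + racemization catalyst, rate k3*[racemization catalyst]*[left-handed substrate] forward; the back reaction follows from the equilibrium constant (k = 78.8 L mol⁻¹ h⁻¹)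
    reagent + racemization catalyst → spent catalyst (k = 2.40 L mol⁻¹ h⁻¹)
    precatalyst → racemization catalyst (k = 0.999 h⁻¹)

In the flask, 26 % of the right-handed substrate stands at 12 h, which is 1.95 half-lives; the ratio then puts the left-handed substrate at 3.12 %, and it stands at 4.2 %. The neighbour flask with 20 mol% of free catalyst runs the clock 1.67 times as fast as 12 mol% does, so I count 3.25 half-lives and expect 10.5 % of the right-handed substrate. That neighbour holds 13 %. From this simulated value the ratio gives 0.511 % of the left-handed substrate, and the neighbour holds 0.90 %.

The readings were computed for substances that don't exist, and the scatter is random.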